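**Plan**

- Retrosynthesis: first the five benzyl C–O bonds are cut, then the ester between the arene's side-chain carbinol and the middle (R)-3-acyloxybutanoic acid, then that acid's ester to (R)-3,4-dihydroxybutanoic acid (carried as its bis-benzyl ether).
- The benzene ring is then cut at its C1–C6 bond. Its hydroxyls on C2 and C4, the ester carbon on C1 and the 2-oxypropyl chain on C6 are the oxygen pattern of a linear 3,5,7-trioxodecanoate (ring C1–C6 = chain C2–C7).
- That triketo ester is cut at its ester C–O bond (acylketene plus benzyl (S)-3-hydroxybutanoate) and at two chain C–C bonds (two Claisen acylations of a dioxinone).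
- Forward: dioxinone → keto-dioxinone → diketo-dioxinone → thermolysis and ketene capture → aldol aromatisation (the only ring formed) → O-benzylation → desilylation → esterification with the preformed side-chain acid → one neutral global hydrogenolysis.
- Stereochemistry: all four centres are bought and never touched at carbon: the arene side-chain carbinol from methyl (R)-3-hydroxybutanoate, the terminal unit from ethyl (S)-3-hydroxybutanoate, the middle unit from tert-butyl (R)-3-hydroxybutanoate, the diol carbon from (R)-benzyl glycidyl ether.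

Key step: step 7

Remark 1: 10 is drawn as the all-keto tautomer although it should be an enol mixture; the ring stereocentres of 11 and the new carbinol of 18 are transient and left undefined; metal enolates, alkoxides and phenoxides made by deprotonation are treated as ionised forms of the numbered compounds.

Remark 2: the terminal diol is carried as two benzyl ethers, not a ketal, so that no acid meets the γ-hydroxy ester (lactonisation risk) at the end; commercial LiHMDS and LDA solutions are assumed.

**Route**

Step 1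
Reactants: 1 2,2,6-trimethyl-4H-1,3-dioxin-4-one
Product: 2 2,2-dimethyl-6-(2-oxopropyl)-4H-1,3-dioxin-4-one
Conditions: 1 (2 equiv), LiHMDS (2 equiv), THF, −78 °C; AcCl (1 equiv); aq. NH4Cl
Reagents that add atoms: acetyl chloride, CC(=O)Cl
Why: The lithium dienolate of the dioxinone is acylated at its γ-carbon (vinylogous Claisen acylation), and the second equivalent of dienolate takes up the acidic proton of the product so that it is not acylated again.

Step 2
Reactants: 3 methyl (R)-3-hydroxybutanoate
Product: 4 methyl (R)-3-(tert-butyldimethylsilyloxy)butanoate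
Conditions: TBSCl, imidazole, DMF, rt
Reagents that add atoms: tert-butyldimethylsilyl chloride, CC(C)(C)[Si](C)(C)Cl
Why: Standard imidazole-promoted silylation of a secondary alcohol, which does not touch the stereocentre.

Step 3
Reactants: 4 methyl (R)-3-(tert-butyldimethylsilyloxy)butanoate
Product: 5 (R)-3-(tert-butyldimethylsilyloxy)-N-methoxy-N-methylbutanamide
Conditions: MeNH(OMe)·HCl, i-PrMgCl, THF, −20 → 0 °C
Reagents that add atoms: N,O-dimethylhydroxylamine hydrochloride, CNOC.Cl
Why: Ester aminolysis by the chloromagnesium amide made in the flask (Weinreb amide synthesis) runs cold enough that the β-silyloxy group is not eliminated.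

Step 4
Reactants: 2 2,2-dimethyl-6-(2-oxopropyl)-4H-1,3-dioxin-4-one; 5 (R)-3-(tert-butyldimethylsilyloxy)-N-methoxy-N-methylbutanamide
Product: 6 6-[(6R)-6-(tert-butyldimethylsilyloxy)-2,4-dioxoheptyl]-2,2-dimethyl-4H-1,3-dioxin-4-one
Conditions: 2, LDA (2.2 equiv), THF, −78 °C; then 5, −78 → −40 °C; aq. NH4Cl
Reagents that add atoms: none
Why: The dianion of the keto-dioxinone reacts at its terminal, more basic carbon with the Weinreb amide (Claisen-type acylation), and the chelated tetrahedral adduct holds until the quench so the acidic 1,3-diketone cannot protonate unreacted dianion.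

Step 5
Reactants: 7 ethyl (S)-3-hydroxybutanoate
Product: 8 benzyl (S)-3-hydroxybutanoate
Conditions: BnOH (3 equiv), Ti(OiPr)4 (5 mol %), 110 °C, EtOH distilled off
Reagents that add atoms: benzyl alcohol, OCc1ccccc1
Why: Titanate-catalysed transesterification exchanges the ester alkyl group under neutral conditions that leave the β-hydroxyl and its stereocentre alone.

Step 6
Reactants: 6 6-[(6R)-6-(tert-butyldimethylsilyloxy)-2,4-dioxoheptyl]-2,2-dimethyl-4H-1,3-dioxin-4-one; 8 benzyl (S)-3-hydroxybutanoate
Product: 10 benzyl (S)-3-{[(R)-9-(tert-butyldimethylsilyloxy)-3,5,7-trioxodecanoyl]oxy}butanoate, via acylketene 9 (not isolated)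
Conditions: 8 (1.2 equiv), PhMe, 110 °C; concentrate and use crude
Reagents that add atoms: none
Why: Retro-hetero-Diels–Alder loss of acetone from the dioxinone gives an acylketene that the secondary alcohol should capture under neutral conditions, so the hindered ester is made without any acylation of a benzoic acid.

Step 7
Reactants: 10 benzyl (S)-3-{[(R)-9-(tert-butyldimethylsilyloxy)-3,5,7-trioxodecanoyl]oxy}butanoate
Product: 12 benzyl (S)-3-{[2,4-dihydroxy-6-((R)-2-(tert-butyldimethylsilyloxy)propyl)benzoyl]oxy}butanoate, via cyclic aldol 11 (not isolated)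
Conditions: Et3N (3 equiv), CH2Cl2, 0 °C → rt; then 10% aq. citric acid
Reagents that add atoms: none
Why: Et3N ionises the doubly activated C2 methylene between the ester and the C3 ketone, the enolate adds to the C7 ketone to form the ring C1–C6 bond, and the cyclic aldol 11 loses water by E1cB and enolises twice to the benzene ring, which makes the sequence irreversible. This is the biomimetic polyketide aldol aromatisation known for 3,5,7-triketo esters obtained from diketo-dioxinones by ketene capture. The single ring closes in the 6-(enolendo)-exo-trig mode. No stereocentre is created, the two ring centres of 11 are erased on aromatisation, and the C9 and butanoate centres are remote and not epimerisable under these conditions. The step needs C2-to-C7 carbon closure to win over Claisen closure of C6 onto the ester and over O-closure to a pyranone: the amine ionises only the three 1,3-dicarbonyl methylenes, only these two of their carbon closures give six-membered rings, the ketone is far more electrophilic than an ester whose leaving group would be a secondary alkoxide, and the absence of acid and heat disfavours the pyranone. The C8 hydrogens next to the silyloxy carbon are not removed by Et3N, so the β-silyloxy ketone should survive until the ring is aromatic.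

Step 8
Reactants: 12 benzyl (S)-3-{[2,4-dihydroxy-6-((R)-2-(tert-butyldimethylsilyloxy)propyl)benzoyl]oxy}butanoate
Product: 13 benzyl (S)-3-{[2,4-bis(benzyloxy)-6-((R)-2-(tert-butyldimethylsilyloxy)propyl)benzoyl]oxy}butanoate
Conditions: BnBr, K2CO3, TBAI (cat.), acetone, 50 °C
Reagents that add atoms: benzyl bromide, BrCc1ccccc1
Why: Williamson etherification of both phenoxides with a weak heterogeneous base that should not enolise the esters, done while the side-chain oxygen is still silylated so no alkoxide can attack the benzoate.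

Step 9
Reactants: 13 benzyl (S)-3-{[2,4-bis(benzyloxy)-6-((R)-2-(tert-butyldimethylsilyloxy)propyl)benzoyl]oxy}butanoate
Product: 14 benzyl (S)-3-{[2,4-bis(benzyloxy)-6-((R)-2-hydroxypropyl)benzoyl]oxy}butanoate
Conditions: HF·pyridine, pyridine, THF, 0 °C → rt; use promptly
Reagents that add atoms: none
Why: Fluoride-driven Si–O cleavage in a buffered acidic medium frees the alcohol without forming an alkoxide, so lactonisation onto the neighbouring, doubly ortho-substituted benzoate should stay slow.

Step 10
Reactants: 15 (R)-benzyl glycidyl ether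
Product: 16 (R)-1-(benzyloxy)pent-4-en-2-ol
Conditions: CH2=CHMgBr, CuI (10 mol %), THF, −30 → 0 °C; aq. NH4Cl
Reagents that add atoms: vinylmagnesium bromide, C=C[Mg]Br
Why: Copper-catalysed Grignard opening of a terminal epoxide occurs by SN2 at the unsubstituted carbon, so the stereocentre of the glycidyl ether is carried over unchanged.

Step 11
Reactants: 16 (R)-1-(benzyloxy)pent-4-en-2-ol
Product: 17 (R)-4,5-bis(benzyloxy)pent-1-ene
Conditions: NaH, BnBr, TBAI (cat.), THF, 0 °C → rt
Reagents that add atoms: benzyl bromide, BrCc1ccccc1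
Why: Williamson etherification of the secondary alkoxide, with no acidic or eliminable site elsewhere in the molecule.

Step 12
Reactants: 17 (R)-4,5-bis(benzyloxy)pent-1-ene
Product: 19 (R)-3,4-bis(benzyloxy)butanal, via diol 18 (not isolated)
Conditions: OsO4 (2 mol %), NaIO4, 2,6-lutidine, dioxane/H2O 3:1, rt
Reagents that add atoms: sodium periodate, [Na+].[O-]I(=O)(=O)=O (terminal oxidant; its oxygen reaches the product through catalytic osmium tetroxide, O=[Os](=O)(=O)=O)
Why: Lemieux–Johnson oxidation (catalytic dihydroxylation, then periodate glycol cleavage) cuts the terminal alkene without affecting benzyl ethers, and the lutidine buffer limits β-elimination from the β-benzyloxy aldehyde.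

Step 13
Reactants: 19 (R)-3,4-bis(benzyloxy)butanal
Product: 20 (R)-3,4-bis(benzyloxy)butanoic acid
Conditions: NaClO2, NaH2PO4, 2-methyl-2-butene, t-BuOH/H2O, rt
Reagents that add atoms: sodium chlorite, [Na+].[O-]Cl=O
Why: Pinnick oxidation converts the aldehyde to the acid under buffered conditions that tolerate benzyl ethers and a β-alkoxy group.

Step 14
Reactants: 20 (R)-3,4-bis(benzyloxy)butanoic acid; 21 tert-butyl (R)-3-hydroxybutanoate
Product: 22 tert-butyl (R)-3-{[(R)-3,4-bis(benzyloxy)butanoyl]oxy}butanoate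
Conditions: DIC, DMAP (cat.), CH2Cl2, 0 °C → rt
Reagents that add atoms: none
Why: Steglich esterification forms the acyl C–O bond with retention at the carbinol carbon, and the activated acid carries only a poor β-leaving group (benzyloxide).

Step 15
Reactants: 22 tert-butyl (R)-3-{[(R)-3,4-bis(benzyloxy)butanoyl]oxy}butanoate
Product: 23 (R)-3-{[(R)-3,4-bis(benzyloxy)butanoyl]oxy}butanoic acid
Conditions: TFA/CH2Cl2 1:4, 0 °C → rt
Reagents that add atoms: none
Why: Acidolysis of the tert-butyl ester through the tert-butyl cation leaves the benzyl ethers and the internal secondary ester intact.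

Step 16
Reactants: 14 benzyl (S)-3-{[2,4-bis(benzyloxy)-6-((R)-2-hydroxypropyl)benzoyl]oxy}butanoate; 23 (R)-3-{[(R)-3,4-bis(benzyloxy)butanoyl]oxy}butanoic acid
Product: 24 benzyl (S)-3-{[2,4-bis(benzyloxy)-6-((R)-2-{[(R)-3-{[(R)-3,4-bis(benzyloxy)butanoyl]oxy}butanoyl]oxy}propyl)benzoyl]oxy}butanoate
Conditions: DIC, DMAP (0.2 equiv), CH2Cl2, 0 °C → rt
Reagents that add atoms: none
Why: Steglich esterification acylates the secondary alcohol with retention, and low temperature with little DMAP is meant to keep acyl transfer faster than E1cB loss of the β-acyloxy group from the activated acid.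

Step 17
Reactants: 24 benzyl (S)-3-{[2,4-bis(benzyloxy)-6-((R)-2-{[(R)-3-{[(R)-3,4-bis(benzyloxy)butanoyl]oxy}butanoyl]oxy}propyl)benzoyl]oxy}butanoate
Product: 25 target
Conditions: H2 (1 atm), 10% Pd/C, EtOAc/EtOH, rt
Reagents that add atoms: none
Why: Catalytic hydrogenolysis removes the benzyl ester, both aryl benzyl ethers and both alkyl benzyl ethers in one neutral operation, so the four aliphatic esters, the homobenzylic C–O bond and the γ-hydroxy ester are not exposed to acid or base.

**Compound list**

1 | 2,2,6-trimethyl-4H-1,3-dioxin-4-one | CC1=CC(=O)OC(C)(C)O1 | starting material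
2 | 2,2-dimethyl-6-(2-oxopropyl)-4H-1,3-dioxin-4-one | CC(=O)CC1=CC(=O)OC(C)(C)O1 | intermediate
3 | methyl (R)-3-hydroxybutanoate | C[C@@H](O)CC(=O)OC | starting material
4 | methyl (R)-3-(tert-butyldimethylsilyloxy)butanoate | C[C@@H](O[Si](C)(C)C(C)(C)C)CC(=O)OC | intermediate
5 | (R)-3-(tert-butyldimethylsilyloxy)-N-methoxy-N-methylbutanamide | C[C@@H](O[Si](C)(C)C(C)(C)C)CC(=O)N(C)OC | intermediate
6 | 6-[(6R)-6-(tert-butyldimethylsilyloxy)-2,4-dioxoheptyl]-2,2-dimethyl-4H-1,3-dioxin-4-one | C[C@@H](O[Si](C)(C)C(C)(C)C)CC(=O)CC(=O)CC1=CC(=O)OC(C)(C)O1 | intermediate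
7 | ethyl (S)-3-hydroxybutanoate | C[C@H](O)CC(=O)OCC | starting material
8 | benzyl (S)-3-hydroxybutanoate | C[C@H](O)CC(=O)OCc1ccccc1 | intermediate
9 | (R)-9-(tert-butyldimethylsilyloxy)-3,5,7-trioxodec-1-en-1-one (acylketene) | C[C@@H](O[Si](C)(C)C(C)(C)C)CC(=O)CC(=O)CC(=O)C=C=O | intermediate
10 | benzyl (S)-3-{[(R)-9-(tert-butyldimethylsilyloxy)-3,5,7-trioxodecanoyl]oxy}butanoate | C[C@@H](O[Si](C)(C)C(C)(C)C)CC(=O)CC(=O)CC(=O)CC(=O)O[C@@H](C)CC(=O)OCc1ccccc1 | intermediate
11 | benzyl (S)-3-{[2-hydroxy-4,6-dioxo-2-((R)-2-(tert-butyldimethylsilyloxy)propyl)cyclohexane-1-carbonyl]oxy}butanoate (cyclic aldol, ring centres undefined) | C[C@@H](O[Si](C)(C)C(C)(C)C)CC1(O)CC(=O)CC(=O)C1C(=O)O[C@@H](C)CC(=O)OCc2ccccc2 | intermediate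
12 | benzyl (S)-3-{[2,4-dihydroxy-6-((R)-2-(tert-butyldimethylsilyloxy)propyl)benzoyl]oxy}butanoate | C[C@@H](O[Si](C)(C)C(C)(C)C)Cc1cc(O)cc(O)c1C(=O)O[C@@H](C)CC(=O)OCc2ccccc2 | intermediate
13 | benzyl (S)-3-{[2,4-bis(benzyloxy)-6-((R)-2-(tert-butyldimethylsilyloxy)propyl)benzoyl]oxy}butanoate | C[C@@H](O[Si](C)(C)C(C)(C)C)Cc1cc(OCc2ccccc2)cc(OCc3ccccc3)c1C(=O)O[C@@H](C)CC(=O)OCc4ccccc4 | intermediate
14 | benzyl (S)-3-{[2,4-bis(benzyloxy)-6-((R)-2-hydroxypropyl)benzoyl]oxy}butanoate | C[C@@H](O)Cc1cc(OCc2ccccc2)cc(OCc3ccccc3)c1C(=O)O[C@@H](C)CC(=O)OCc4ccccc4 | intermediate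
15 | (R)-benzyl glycidyl ether | C1[C@@H](O1)COCc2ccccc2 | starting material
16 | (R)-1-(benzyloxy)pent-4-en-2-ol | C=CC[C@@H](O)COCc1ccccc1 | intermediate
17 | (R)-4,5-bis(benzyloxy)pent-1-ene | C=CC[C@@H](OCc1ccccc1)COCc2ccccc2 | intermediate
18 | (4R)-4,5-bis(benzyloxy)pentane-1,2-diol (C2 undefined) | OCC(O)C[C@@H](OCc1ccccc1)COCc2ccccc2 | intermediate
19 | (R)-3,4-bis(benzyloxy)butanal | O=CC[C@@H](OCc1ccccc1)COCc2ccccc2 | intermediate
20 | (R)-3,4-bis(benzyloxy)butanoic acid | OC(=O)C[C@@H](OCc1ccccc1)COCc2ccccc2 | intermediate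
21 | tert-butyl (R)-3-hydroxybutanoate | C[C@@H](O)CC(=O)OC(C)(C)C | starting material
22 | tert-butyl (R)-3-{[(R)-3,4-bis(benzyloxy)butanoyl]oxy}butanoate | C[C@H](CC(=O)OC(C)(C)C)OC(=O)C[C@@H](OCc1ccccc1)COCc2ccccc2 | intermediate
23 | (R)-3-{[(R)-3,4-bis(benzyloxy)butanoyl]oxy}butanoic acid | C[C@H](CC(=O)O)OC(=O)C[C@@H](OCc1ccccc1)COCc2ccccc2 | intermediate
24 | benzyl (S)-3-{[2,4-bis(benzyloxy)-6-((R)-2-{[(R)-3-{[(R)-3,4-bis(benzyloxy)butanoyl]oxy}butanoyl]oxy}propyl)benzoyl]oxy}butanoate | C[C@H](CC(=O)O[C@H](C)Cc1cc(OCc2ccccc2)cc(OCc3ccccc3)c1C(=O)O[C@@H](C)CC(=O)OCc4ccccc4)OC(=O)C[C@@H](OCc5ccccc5)COCc6ccccc6 | intermediate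
25 | (S)-3-{[2,4-dihydroxy-6-((R)-2-{[(R)-3-{[(R)-3,4-dihydroxybutanoyl]oxy}butanoyl]oxy}propyl)benzoyl]oxy}butanoic acid | C[C@H](CC(=O)O[C@H](C)Cc1cc(O)cc(O)c1C(=O)O[C@@H](C)CC(=O)O)OC(=O)C[C@@H](O)CO | target

**Count**

Total steps: 17.
Longest linear sequence: 9 steps (3 → 4 → 5 → 6 → 10 → 12 → 13 → 14 → 24 → 25; steps 2, 3, 4, 6, 7, 8, 9, 16, 17).

**Steps most likely to fail, with fallbacks**

Step 7. The chain may close through oxygen to a pyranone instead of through carbon, dehydration of the aldol may stall, or the silyloxy group may be lost by elimination before the ring is aromatic. The fallback sets out from 6 and aromatises before the ester is made. Et3N in CH2Cl2 should bring about the same aldol–dehydration with the dioxinone C5 as the nucleophile, giving 7-hydroxy-2,2-dimethyl-5-[(R)-2-(tert-butyldimethylsilyloxy)propyl]-4H-1,3-benzodioxin-4-one F1. This ring has no free ester to compete and no alkoxide to expel. Irradiation of F1 at about 300 nm in CH2Cl2 with alcohol 8 should expel acetone, and the quinone ketene so formed is captured by 8 under neutral conditions. This returns to the route at 12.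

Step 4. The dianion may be quenched by proton transfer, acylate on oxygen, or react incompletely with the amide. The fallback sets out from 4 and 2 and replaces acylation by aldol addition and oxidation. DIBAL-H (CH2Cl2, −78 °C) reduces 4 to (R)-3-(tert-butyldimethylsilyloxy)butanal F2. The dianion of 2 (LDA, THF, −78 °C) adds to F2 irreversibly and without forming an acidic product, giving 6-[(6R)-6-(tert-butyldimethylsilyloxy)-4-hydroxy-2-oxoheptyl]-2,2-dimethyl-4H-1,3-dioxin-4-one F3 as a carbinol epimer mixture. Dess–Martin periodinane oxidises F3 to the 1,3-diketone. This returns to the route at 6.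

Step 16. The activated β-acyloxy acid may lose its acyloxy group by E1cB to a crotonate, and the hydroxy ester may translactonise onto the neighbouring benzoate while acylation is slow. The fallback sets out from 14 and 4 and builds the side chain one unit at a time, so that each activated acid has only a poor β-leaving group. LiOH (THF/H2O) hydrolyses 4 to (R)-3-(tert-butyldimethylsilyloxy)butanoic acid F4. DIC/DMAP joins F4 to 14 to give benzyl (S)-3-{[2,4-bis(benzyloxy)-6-((R)-2-{[(R)-3-(tert-butyldimethylsilyloxy)butanoyl]oxy}propyl)benzoyl]oxy}butanoate F5. HF·pyridine removes the silyl group to give benzyl (S)-3-{[2,4-bis(benzyloxy)-6-((R)-2-{[(R)-3-hydroxybutanoyl]oxy}propyl)benzoyl]oxy}butanoate F6. DIC/DMAP acylation of F6 with acid 20 returns to the route at 24.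

**Further compounds**

F1 | step 7 | 7-hydroxy-2,2-dimethyl-5-[(R)-2-(tert-butyldimethylsilyloxy)propyl]-4H-1,3-benzodioxin-4-one | C[C@@H](O[Si](C)(C)C(C)(C)C)Cc1cc(O)cc2OC(C)(C)OC(=O)c12
F2 | step 4 | (R)-3-(tert-butyldimethylsilyloxy)butanal | C[C@@H](O[Si](C)(C)C(C)(C)C)CC=O
F3 | step 4 | 6-[(6R)-6-(tert-butyldimethylsilyloxy)-4-hydroxy-2-oxoheptyl]-2,2-dimethyl-4H-1,3-dioxin-4-one | C[C@@H](O[Si](C)(C)C(C)(C)C)CC(O)CC(=O)CC1=CC(=O)OC(C)(C)O1
F4 | step 16 | (R)-3-(tert-butyldimethylsilyloxy)butanoic acid | C[C@@H](O[Si](C)(C)C(C)(C)C)CC(=O)O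
F5 | step 16 | benzyl (S)-3-{[2,4-bis(benzyloxy)-6-((R)-2-{[(R)-3-(tert-butyldimethylsilyloxy)butanoyl]oxy}propyl)benzoyl]oxy}butanoate | C[C@@H](O[Si](C)(C)C(C)(C)C)CC(=O)O[C@H](C)Cc1cc(OCc2ccccc2)cc(OCc3ccccc3)c1C(=O)O[C@@H](C)CC(=O)OCc4ccccc4
F6 | step 16 | benzyl (S)-3-{[2,4-bis(benzyloxy)-6-((R)-2-{[(R)-3-hydroxybutanoyl]oxy}propyl)benzoyl]oxy}butanoate | C[C@@H](O)CC(=O)O[C@H](C)Cc1cc(OCc2ccccc2)cc(OCc3ccccc3)c1C(=O)O[C@@H](C)CC(=O)OCc4ccccc4
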